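The ten-membered ring of the target carries O2 and O7 in a 1,6-relationship on either side of the diene C3=C4–C5=C6. A double oxy-Cope shift of a 1,2-dialkynyl-1,2-diol leaves exactly this pattern. The ring is therefore grown rather than cyclised. A trans-decalin (six-ring C1–C2–C7–C8–C9–C10 fused to ring C1/C10–C14), with ethynyl on C2 and a 3-silyloxypropynyl group on C7, is ionised to its bis-alkoxide. C4–C5 forms as C2–C7 breaks, and protonation gives the 3,5-diene-2,7-dione in one operation. All sp3 stereocentres except C2 and C7 are set beforehand on the rigid decalin, which is made from (R)-Wieland–Miescher ketone.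

Key step: step 22

Assumption (numbering and faces): briarane numbering is used for every intermediate (C15 = methyl on C1, C16 on C5, C17/C18/C19 = side chain on C8, C20 = methylene on C11); α is the face of H10 and β the face of C15.

Remark (absolute configuration): C1 of the target corresponds to the R enantiomer of the Wieland–Miescher ketone, so D-proline is needed and not the natural amino acid.

Remark (precursor design):
- An axial alkyne on C7 would sit syn-axial to both C15 and O9, a position no acetylide can reach.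
- The route therefore aims at the trans-diaxial 2,7-diol with both alkynes equatorial.
- The alkynes stay gauche at about 60°, the two alkoxides are anti, and O7 is anti to O8, so no 1,2-silyl shift can occur.
- C2 and C7 become trigonal in the key step, so their configuration has no other consequence.

Remark (protecting groups):
- O8 is a triethylsilyl ether that falls with fluoride.
- O16 is a tert-butyldiphenylsilyl ether, so O19 can be released first.
- The ring-cis C5=C6 bond is E by the sequence rule, because C16 outranks C4.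

Step 1
Reactants: 1 2-methylcyclohexane-1,3-dione; 2 methyl vinyl ketone
Product: 3 2-methyl-2-(3-oxobutyl)cyclohexane-1,3-dione
Conditions: AcOH (cat.), hydroquinone (cat.), H2O, 75 °C
Reagents that add atoms: none
Why: Michael addition of the 1,3-dione enol to the enone makes the C1–C2 bond and the still prochiral quaternary carbon C1.

Step 2
Reactants: 3 2-methyl-2-(3-oxobutyl)cyclohexane-1,3-dione
Product: 4 (R)-Wieland–Miescher ketone (C8 enone with C9=C10; C14 ketone)
Conditions: D-proline (cat.), DMSO, rt; crystallisation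
Reagents that add atoms: none
Why: In the Hajos–Parrish–Eder–Sauer–Wiechert enamine aldol condensation (C9–C10 bond), the D-amino acid selects the enantiotopic ring carbonyl that leaves C1 R, the mirror image of the L-proline product, and crystallisation should raise the enantiomeric purity.

Step 3
Reactants: 4 (R)-Wieland–Miescher ketone
Product: 5 11-methylene dienone (C8(=O)–C9=C10–C11=C20H2; C14 ketone)
Conditions: CH2(OEt)2, POCl3, NaOAc, CHCl3, reflux
Reagents that add atoms: diethoxymethane, CCOCOCC
Why: Vinylogous (gamma) alkoxymethylation of the dienol ether formed in situ, followed by loss of ethanol, is the one-pot 6-methylenation known for 4-en-3-one steroids; it puts C20 on C11 and leaves the unconjugated C14 ketone alone.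

Step 4
Reactants: 5 11-methylene dienone
Product: 6 9β,10β-epoxy ketone
Conditions: 30% H2O2, NaOH (cat.), MeOH, 0 °C
Reagents that add atoms: hydrogen peroxide, OO
Why: In this Weitz–Scheffer epoxidation the hard hydroperoxide anion should add 1,4 at C10 rather than 1,6 at C20, and from the β face as in angular-methyl octalones, which sets C9 (O β) and puts the oxygen to be displaced on the β face of C10.

Step 5
Reactants: 6 9β,10β-epoxy ketone
Product: 7 trans-decalin ketol (9β-OH; 10α-H; C11=C20H2; C8 and C14 ketones)
Conditions: Pd2(dba)3·CHCl3 (cat.), PBu3, HCO2H, Et3N, dioxane, rt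
Reagents that add atoms: none
Why: In this palladium-catalysed formate hydrogenolysis of an alkenyl epoxide, zerovalent palladium opens the allylic C10–O bond with inversion (metal on the α face) and hands the formate-derived hydride to the more substituted allyl terminus, which sets 10α-H (trans fusion), keeps 9β-OH and leaves the alkene exocyclic.

Step 6
Reactants: 7 trans-decalin ketol
Product: 8 9β-silyl ether C8 silyl enol ether (C7=C8; C14 ketone free)
Conditions: TBSOTf (2.1 equiv), Et3N, CH2Cl2, −78 to −30 °C
Reagents that add atoms: tert-butyldimethylsilyl triflate, CC(C)(C)[Si](C)(C)OS(=O)(=O)C(F)(F)F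
Why: In this O-silylation and soft enolisation the enol ether forms towards C7 because H9 is equatorial and lies in the nodal plane of the carbonyl, while the neopentyl C14 carbonyl, screened by C15 and the peri C2 methylene, should lag behind the bulky triflate at low temperature.

Step 7
Reactants: 8 9β-silyl ether C8 silyl enol ether
Product: 9 14α-alcohol
Conditions: LiBH(s-Bu)3 (L-Selectride), THF, −78 °C; H2O
Reagents that add atoms: none
Why: With C8 masked, C14 is the only ketone, and the bulky trialkylborohydride avoids the three syn-axial hydrogens of the α face (H10, H12, H2) and enters along the equatorial path, giving the axial 14α-alcohol as in the reduction of 4,4-dimethyl-3-oxo triterpenoids to 3α-alcohols.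

Step 8
Reactants: 9 14α-alcohol
Product: 10 9β,14α-bis(silyl ether) C8 silyl enol ether
Conditions: TBSOTf, 2,6-lutidine, CH2Cl2, 0 °C
Reagents that add atoms: tert-butyldimethylsilyl triflate, CC(C)(C)[Si](C)(C)OS(=O)(=O)C(F)(F)F
Why: Silyl ether formation with the triflate copes with an axial neopentyl alcohol and leaves the enol ether untouched.

Step 9
Reactants: 10 9β,14α-bis(silyl ether) C8 silyl enol ether
Product: 11 C8 enone with C2=C7
Conditions: Pd(OAc)2 (1.1 equiv), MeCN, 40 °C
Reagents that add atoms: none
Why: In the Saegusa–Ito oxidation divalent palladium binds C7 and β-hydride loss from C2 gives the enone, with the isolated methylene group as a spectator.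

Step 10
Reactants: 11 C8 enone with C2=C7; 12 methyl propanoate
Product: 14 aldol adduct (8β-OH; ester side chain α; C17 as in the target), via lithium enolate 13 (not isolated)
Conditions: LiN(i-Pr)2, THF, −78 °C; then 11; AcOH quench at −78 °C
Reagents that add atoms: none
Why: In this ester-enolate aldol addition (1,2 because C2 is neopentyl) attack occurs on the α face, anti to the axial 9β-silyloxy group, through a Zimmerman–Traxler chair with the C9 branch and the enolate methyl (trans to OLi) both equatorial; this sets C17, whereas the C8 carbinol centre made here is erased in step 13.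

Step 11
Reactants: 14 aldol adduct
Product: 15 8,19-diol
Conditions: LiAlH4, Et2O, 0 °C
Reagents that add atoms: none
Why: Hydride reduction of the ester to the primary C19 alcohol removes the acidity of H17 before any later base can epimerise C17.

Step 12
Reactants: 15 8,19-diol
Product: 16 19-silyl ether with free tertiary allylic 8-OH
Conditions: TBSCl, imidazole, CH2Cl2, 0 °C
Reagents that add atoms: tert-butyldimethylsilyl chloride, CC(C)(C)[Si](C)(C)Cl
Why: Selective silylation protects the primary alcohol, because the tertiary allylic alcohol is too hindered for the silyl chloride.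

Step 13
Reactants: 16 19-silyl ether with free tertiary allylic 8-OH
Product: 17 C2 enone with C7=C8 bearing the side chain
Conditions: pyridinium chlorochromate C5H5NH[CrO3Cl], 4 Å MS, CH2Cl2, rt
Reagents that add atoms: pyridinium chlorochromate, [O-][Cr](=O)(=O)Cl.c1cc[nH+]cc1
Why: In the Babler–Dauben oxidative transposition the tertiary allylic chromate ester passes an oxygen to C2 by a [3,3] shift and is oxidised there (the old C8 oxygen leaves with chromium), which gives the C2 ketone, moves the alkene to C7=C8 and does not touch C17.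

Step 14
Reactants: 17 C2 enone with C7=C8
Product: 18 7α,8α-epoxy ketone
Conditions: t-BuOOH, benzyltrimethylammonium hydroxide (cat.), THF, 0 °C to rt
Reagents that add atoms: tert-butyl hydroperoxide, CC(C)(C)OO
Why: This Weitz–Scheffer epoxidation ignores the electron-rich methylene group; the peroxide anion adds to C8 axially from the α face, anti to the 9β-silyloxy group and away from C15, which sets O8 α and the side chain β as in the target.

Step 15
Reactants: 18 7α,8α-epoxy ketone
Product: 19 8α-hydroxy C2 ketone (C7H2)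
Conditions: SmI2, THF–MeOH, −78 °C
Reagents that add atoms: none
Why: In the samarium diiodide reduction of an α,β-epoxy ketone, electron transfer to the C2 carbonyl breaks only the α C7–O bond, so the tertiary C8–O bond keeps its configuration.

Step 16
Reactants: 19 8α-hydroxy C2 ketone
Product: 20 8α-triethylsilyl ether C2 triethylsilyl enol ether (C2=C7)
Conditions: TESOTf (3 equiv), Et3N, CH2Cl2, 0 °C to rt
Reagents that add atoms: triethylsilyl triflate, CC[Si](CC)(CC)OS(=O)(=O)C(F)(F)F
Why: Silyl triflate–amine silylation uses no strong base, so retro-aldol cleavage is avoided, and an excess of the smaller triflate at room temperature caps O8 and turns the hindered C2 ketone into its only possible enol ether.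

Step 17
Reactants: 20 8α-triethylsilyl ether C2 triethylsilyl enol ether
Product: 22 7α-hydroxy C2 ketone (O8 still silylated), via 7-triethylsilyloxy ketone 21 (not isolated)
Conditions: mCPBA (1.05 equiv), CH2Cl2–hexane, −20 °C; then AcOH–THF–H2O, rt
Reagents that add atoms: 3-chloroperbenzoic acid, OOC(=O)c1cccc(Cl)c1
Why: In the Rubottom oxidation the enol ether is epoxidised far faster than the 1,1-disubstituted alkene, silyl migration gives 21, and mild acid frees only the secondary α-keto silyl ether; α attack is expected because C15 and O9 close the β face, but C7 becomes a ketone in step 19.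

Step 18
Reactants: 22 7α-hydroxy C2 ketone; 23 ethynylmagnesium bromide
Product: 24 2-ethynyl 2,7-diol (2-OH α axial; alkyne β equatorial)
Conditions: HC≡CMgBr (excess), LaCl3·2LiCl, THF, 0 °C to rt
Reagents that add atoms: none
Why: In this lanthanum-assisted Grignard 1,2-addition the 7-alkoxide formed first suppresses enolisation, and the syn-axial silyl ethers on O8 and O14 close the α face, so the slim nucleophile should enter along the equatorial path; C2 is flattened again in step 22.

Step 19
Reactants: 24 2-ethynyl 2,7-diol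
Product: 25 2-ethynyl-2-hydroxy C7 ketone
Conditions: IBX (2-iodoxybenzoic acid), DMSO, rt
Reagents that add atoms: none
Why: IBX oxidises the only secondary alcohol without cleaving the 1,2-diol and gives a ketone that has no α-hydrogen.

Step 20
Reactants: 26 propargyl alcohol
Product: 27 tert-butyldiphenylsilyl propargyl ether
Conditions: TBDPSCl, imidazole, CH2Cl2, rt
Reagents that add atoms: tert-butyldiphenylsilyl chloride, CC(C)(C)[Si](Cl)(c1ccccc1)c1ccccc1
Why: Standard silylation gives an ether on the future O16 that survives the later selective release of O19.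

Step 21
Reactants: 25 2-ethynyl-2-hydroxy C7 ketone; 27 tert-butyldiphenylsilyl propargyl ether
Product: 29 2,7-dialkynyl trans-decalin-2,7-diol (diol trans-diaxial; both alkynes equatorial), via lithium acetylide 28 (not isolated)
Conditions: n-BuLi, THF, −78 °C; then 25 (excess acetylide), −78 to 0 °C; H2O
Reagents that add atoms: none
Why: In this acetylide 1,2-addition to a non-enolisable ketone, C15 and O9 close the axial (β) path, so the nucleophile, held by the lithium alkoxide on O2, should enter equatorially and end gauche to the C2 alkyne, while the low temperature holds back any α-ketol shift.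

Step 22
Reactants: 29 2,7-dialkynyl trans-decalin-2,7-diol
Product: 32 ten-membered (3Z,5E)-3,5-diene-2,7-dione, via dipotassium bis-alkoxide 30 (not isolated), via ring-expanded bis-allenolate 31 (not isolated)
Conditions: KN(SiMe3)2 (2.1 equiv), 18-crown-6, THF, −78 to 0 °C; cannulation into AcOH–THF at −78 °C
Reagents that add atoms: none
Why: Proposed new method: deprotonation of both tertiary carbinols gives 30, whose oxygen lone pairs weaken the strained C2–C7 bond, so a six-centre [3,3] shift through the gauche diequatorial alkynes should join C4 to C5, break C2–C7 and give bis-allenolate 31, which the cold acid protonates at C3 and C6. The closest known reaction types are the dianionic oxy-Cope expansion of 1,2-divinylcyclohexane-1,2-diols to cyclodecane-1,6-diones, the thermal acetylenic oxy-Cope and the 1,5-hexadiyne Cope rearrangement; the doubly acetylenic, doubly anionic version on a ring has not been shown. The ten-membered ring is closed by a four-atom ring expansion (bond formation inside a cyclic six-centre array with cleavage of a ring bond), not by end-to-end cyclisation, so no high dilution is needed. No stereocentre is made, but the step must deliver Z at C3=C4 and the ring-cis geometry at C5=C6, and this rests on protonation of each central allene carbon from outside the ring (syn to H4 and syn to C16), because the inner lobe points across the ring. The driving force is enolate formation plus release of the threefold syn-axial contacts on both faces of the six-ring (C15/O7/O9 and O14/O2/O8), and low temperature with inverse quench is meant to outrun four-electron closure of the bis-allene and loss of acetylide. Only 2.1 equivalents of base are used because H4 is about as acidic as the carbinols, so any acetylide is a resting state that drains through the irreversible shift.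

Step 23
Reactants: 32 ten-membered (3Z,5E)-3,5-diene-2,7-dione
Product: 33 (2S,7S)-diol
Conditions: (R)-tetrahydro-1-methyl-3,3-diphenyl-1H,3H-pyrrolo[1,2-c][1,3,2]oxazaborole ((R)-Me-CBS), catecholborane, toluene, −78 to −40 °C
Reagents that add atoms: none
Why: In this twofold Corey–Bakshi–Shibata 1,2-reduction both carbonyls show the same local shape (fully substituted sp3 carbon C1 or C8 as the large group, flat alkenyl as the small one), so one catalyst enantiomer should set C2 and C7 in the required sense, and catecholborane spares the methylene group.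

Step 24
Reactants: 33 (2S,7S)-diol
Product: 34 2,7,8,19-tetraol (O9, O14 and O16 still silylated)
Conditions: HF·pyridine, pyridine, THF, 0 °C
Reagents that add atoms: none
Why: Buffered fluoride desilylation is graded by hindrance and silyl type: it removes the primary tert-butyldimethylsilyl and the triethylsilyl group, keeps the hindered secondary ethers and the diphenylsilyl ether, and is mild enough for the allylic alcohols.

Step 25
Reactants: 34 2,7,8,19-tetraol
Product: 36 7,19-lactone, via lactol 35 (not isolated)
Conditions: TEMPO (cat.), PhI(OAc)2, CH2Cl2, rt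
Reagents that add atoms: none
Why: In this oxoammonium oxidative lactonisation of a 1,4-diol the unhindered primary C19 alcohol is oxidised first, the aldehyde is caught by O7 as a five-ring lactol (O9 is blocked) and oxidised on, and the hindered secondary allylic alcohols react more slowly.

Step 26
Reactants: 36 7,19-lactone
Product: 37 2,8,9,14,16-pentaol lactone
Conditions: HF·pyridine (excess), MeCN, rt
Reagents that add atoms: none
Why: Exhaustive acidic fluoride desilylation avoids the basic conditions under which the lactone could move to O9 or the β-hydroxy lactone could undergo retro-aldol cleavage.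

Step 27
Reactants: 37 2,8,9,14,16-pentaol lactone
Product: 38 target CNP0269068.1
Conditions: Ac2O, DMAP, pyridine, rt
Reagents that add atoms: acetic anhydride, CC(=O)OC(C)=O
Why: DMAP-catalysed acetylation esterifies the primary O16 and the secondary O2, O9 and O14, whereas the tertiary, hydrogen-bonded 8-OH stays free.

Compound list
1 | 2-methylcyclohexane-1,3-dione | CC1C(=O)CCCC1=O | starting material
2 | methyl vinyl ketone | CC(=O)C=C | starting material
3 | 2-methyl-2-(3-oxobutyl)cyclohexane-1,3-dione | CC(=O)CCC1(C)C(=O)CCCC1=O | intermediate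
4 | (R)-Wieland–Miescher ketone | C1CCC(=O)[C@]2(C)CCC(=O)C=C12 | intermediate
5 | 11-methylene dienone, C14 ketone | C=C1CCC(=O)[C@]2(C)CCC(=O)C=C12 | intermediate
6 | 9β,10β-epoxy C8 ketone, C11 methylene, C14 ketone | C=C1CCC(=O)[C@]2(C)CCC(=O)[C@H]3O[C@@]123 | intermediate
7 | trans-decalin ketol, 9β-OH, 10α-H | C=C1CCC(=O)[C@]2(C)CCC(=O)[C@@H](O)[C@@H]12 | intermediate
8 | 9β-OTBS, C8 TBS enol ether (C7=C8), C14 ketone | C=C1CCC(=O)[C@]2(C)CC=C(O[Si](C)(C)C(C)(C)C)[C@@H](O[Si](C)(C)C(C)(C)C)[C@@H]12 | intermediate
9 | 14α-alcohol of 8 | C=C1CC[C@H](O)[C@]2(C)CC=C(O[Si](C)(C)C(C)(C)C)[C@@H](O[Si](C)(C)C(C)(C)C)[C@@H]12 | intermediate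
10 | 9β,14α-bis-OTBS, C8 TBS enol ether | C=C1CC[C@H](O[Si](C)(C)C(C)(C)C)[C@]2(C)CC=C(O[Si](C)(C)C(C)(C)C)[C@@H](O[Si](C)(C)C(C)(C)C)[C@@H]12 | intermediate
11 | C8 enone, C2=C7 | C=C1CC[C@H](O[Si](C)(C)C(C)(C)C)[C@]2(C)C=CC(=O)[C@@H](O[Si](C)(C)C(C)(C)C)[C@@H]12 | intermediate
12 | methyl propanoate | CCC(=O)OC | starting material
13 | lithium enolate of 12, methyl trans to OLi | C/C=C(/[O-])OC.[Li+] | intermediate
14 | aldol adduct, 8β-OH, side chain α, C17 set | C=C1CC[C@H](O[Si](C)(C)C(C)(C)C)[C@]2(C)C=C[C@](O)([C@@H](C)C(=O)OC)[C@@H](O[Si](C)(C)C(C)(C)C)[C@@H]12 | intermediate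
15 | 8,19-diol | C=C1CC[C@H](O[Si](C)(C)C(C)(C)C)[C@]2(C)C=C[C@](O)([C@@H](C)CO)[C@@H](O[Si](C)(C)C(C)(C)C)[C@@H]12 | intermediate
16 | 19-OTBS tertiary allylic alcohol | C=C1CC[C@H](O[Si](C)(C)C(C)(C)C)[C@]2(C)C=C[C@](O)([C@@H](C)CO[Si](C)(C)C(C)(C)C)[C@@H](O[Si](C)(C)C(C)(C)C)[C@@H]12 | intermediate
17 | C2 enone, C7=C8 with side chain | C=C1CC[C@H](O[Si](C)(C)C(C)(C)C)[C@]2(C)C(=O)C=C([C@@H](C)CO[Si](C)(C)C(C)(C)C)[C@@H](O[Si](C)(C)C(C)(C)C)[C@@H]12 | intermediate
18 | 7α,8α-epoxy C2 ketone | C=C1CC[C@H](O[Si](C)(C)C(C)(C)C)[C@]2(C)C(=O)[C@@H]3O[C@]3([C@@H](C)CO[Si](C)(C)C(C)(C)C)[C@@H](O[Si](C)(C)C(C)(C)C)[C@@H]12 | intermediate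
19 | 8α-hydroxy C2 ketone | C=C1CC[C@H](O[Si](C)(C)C(C)(C)C)[C@]2(C)C(=O)C[C@@](O)([C@@H](C)CO[Si](C)(C)C(C)(C)C)[C@@H](O[Si](C)(C)C(C)(C)C)[C@@H]12 | intermediate
20 | 8α-OTES, C2 TES enol ether | C=C1CC[C@H](O[Si](C)(C)C(C)(C)C)[C@]2(C)C(O[Si](CC)(CC)CC)=C[C@@](O[Si](CC)(CC)CC)([C@@H](C)CO[Si](C)(C)C(C)(C)C)[C@@H](O[Si](C)(C)C(C)(C)C)[C@@H]12 | intermediate
21 | 7α,8α-bis-OTES C2 ketone | C=C1CC[C@H](O[Si](C)(C)C(C)(C)C)[C@]2(C)C(=O)[C@H](O[Si](CC)(CC)CC)[C@@](O[Si](CC)(CC)CC)([C@@H](C)CO[Si](C)(C)C(C)(C)C)[C@@H](O[Si](C)(C)C(C)(C)C)[C@@H]12 | intermediate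
22 | 7α-hydroxy-8α-OTES C2 ketone | C=C1CC[C@H](O[Si](C)(C)C(C)(C)C)[C@]2(C)C(=O)[C@H](O)[C@@](O[Si](CC)(CC)CC)([C@@H](C)CO[Si](C)(C)C(C)(C)C)[C@@H](O[Si](C)(C)C(C)(C)C)[C@@H]12 | intermediate
23 | ethynylmagnesium bromide | C#C[Mg]Br | starting material
24 | 2-ethynyl 2α,7α-diol | C=C1CC[C@H](O[Si](C)(C)C(C)(C)C)[C@]2(C)[C@@](O)(C#C)[C@H](O)[C@@](O[Si](CC)(CC)CC)([C@@H](C)CO[Si](C)(C)C(C)(C)C)[C@@H](O[Si](C)(C)C(C)(C)C)[C@@H]12 | intermediate
25 | 2-ethynyl-2α-hydroxy C7 ketone | C=C1CC[C@H](O[Si](C)(C)C(C)(C)C)[C@]2(C)[C@@](O)(C#C)C(=O)[C@@](O[Si](CC)(CC)CC)([C@@H](C)CO[Si](C)(C)C(C)(C)C)[C@@H](O[Si](C)(C)C(C)(C)C)[C@@H]12 | intermediate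
26 | propargyl alcohol | C#CCO | starting material
27 | tert-butyldiphenylsilyl propargyl ether | C#CCO[Si](c1ccccc1)(c1ccccc1)C(C)(C)C | intermediate
28 | lithium acetylide of 27 | [Li]C#CCO[Si](c1ccccc1)(c1ccccc1)C(C)(C)C | intermediate
29 | key-step precursor, 2,7-dialkynyl trans-decalin-2α,7β-diol | C=C1CC[C@H](O[Si](C)(C)C(C)(C)C)[C@]2(C)[C@@](O)(C#C)[C@](O)(C#CCO[Si](c3ccccc3)(c3ccccc3)C(C)(C)C)[C@@](O[Si](CC)(CC)CC)([C@@H](C)CO[Si](C)(C)C(C)(C)C)[C@@H](O[Si](C)(C)C(C)(C)C)[C@@H]12 | intermediate
30 | dipotassium bis-alkoxide of 29 | C=C1CC[C@H](O[Si](C)(C)C(C)(C)C)[C@]2(C)[C@@]([O-])(C#C)[C@]([O-])(C#CCO[Si](c3ccccc3)(c3ccccc3)C(C)(C)C)[C@@](O[Si](CC)(CC)CC)([C@@H](C)CO[Si](C)(C)C(C)(C)C)[C@@H](O[Si](C)(C)C(C)(C)C)[C@@H]12.[K+].[K+] | intermediate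
31 | ten-membered dipotassium bis-allenolate (allene axes not defined) | C=C1CC[C@H](O[Si](C)(C)C(C)(C)C)[C@]2(C)C([O-])=C=CC(CO[Si](c3ccccc3)(c3ccccc3)C(C)(C)C)=C=C([O-])[C@@](O[Si](CC)(CC)CC)([C@@H](C)CO[Si](C)(C)C(C)(C)C)[C@@H](O[Si](C)(C)C(C)(C)C)[C@@H]12.[K+].[K+] | intermediate
32 | key-step product, ten-membered (3Z,5E)-3,5-diene-2,7-dione | C=C1CC[C@H](O[Si](C)(C)C(C)(C)C)[C@]2(C)C(=O)/C=C\C(CO[Si](c3ccccc3)(c3ccccc3)C(C)(C)C)=C/C(=O)[C@@](O[Si](CC)(CC)CC)([C@@H](C)CO[Si](C)(C)C(C)(C)C)[C@@H](O[Si](C)(C)C(C)(C)C)[C@@H]12 | intermediate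
33 | (2S,7S)-diol | C=C1CC[C@H](O[Si](C)(C)C(C)(C)C)[C@]2(C)[C@@H](O)/C=C\C(CO[Si](c3ccccc3)(c3ccccc3)C(C)(C)C)=C/[C@H](O)[C@@](O[Si](CC)(CC)CC)([C@@H](C)CO[Si](C)(C)C(C)(C)C)[C@@H](O[Si](C)(C)C(C)(C)C)[C@@H]12 | intermediate
34 | 2,7,8,19-tetraol | C=C1CC[C@H](O[Si](C)(C)C(C)(C)C)[C@]2(C)[C@@H](O)/C=C\C(CO[Si](c3ccccc3)(c3ccccc3)C(C)(C)C)=C/[C@H](O)[C@@](O)([C@@H](C)CO)[C@@H](O[Si](C)(C)C(C)(C)C)[C@@H]12 | intermediate
35 | 7,19-lactol (C19 not defined) | C=C1CC[C@H](O[Si](C)(C)C(C)(C)C)[C@]2(C)[C@@H](O)/C=C\C(CO[Si](c4ccccc4)(c4ccccc4)C(C)(C)C)=C/[C@@H]3OC(O)[C@H](C)[C@@]3(O)[C@@H](O[Si](C)(C)C(C)(C)C)[C@@H]12 | intermediate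
36 | 7,19-lactone, 2-OH and 8-OH free | C=C1CC[C@H](O[Si](C)(C)C(C)(C)C)[C@]2(C)[C@@H](O)/C=C\C(CO[Si](c4ccccc4)(c4ccccc4)C(C)(C)C)=C/[C@@H]3OC(=O)[C@H](C)[C@@]3(O)[C@@H](O[Si](C)(C)C(C)(C)C)[C@@H]12 | intermediate
37 | 2,8,9,14,16-pentaol lactone | C=C1CC[C@H](O)[C@]2(C)[C@@H](O)/C=C\C(CO)=C/[C@@H]3OC(=O)[C@H](C)[C@@]3(O)[C@@H](O)[C@@H]12 | intermediate
38 | CNP0269068.1 | C=C1CC[C@H](OC(C)=O)[C@]2(C)[C@@H](OC(C)=O)/C=C\C(COC(C)=O)=C/[C@@H]3OC(=O)[C@H](C)[C@@]3(O)[C@@H](OC(C)=O)[C@@H]12 | target

Total step count: 27. Longest linear sequence: 26 (steps 1–19 and 21–27; step 20 is a side branch).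

Steps most likely to fail

Step 22 (key step). The alkyne termini may not come within bonding distance in the locked chair. An alkoxide may expel acetylide. The triethylsilyl group may wander from O8 to the syn-axial O2. The bis-allene may close by a four-electron path, or protonation may give the wrong alkene geometry.

The fallback uses known chemistry and sets out from 29. Semihydrogenation (H2, Pd/CaCO3 poisoned with Pb(OAc)2, quinoline) gives the 2-vinyl-7-[(Z)-propenyl] diol F1. KH and 18-crown-6 in THF trigger the established dianionic oxy-Cope expansion of a 1,2-divinylcyclohexane-1,2-diol to the ten-membered bis-enolate F2. This is trapped with Me3SiCl before any transannular aldol reaction, giving the bis(silyl enol ether) F3. A double Saegusa–Ito oxidation with Pd(OAc)2 removes the transient C5 centre and, after iodine-catalysed equilibration of the diene geometry if needed, returns to the route at 32.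

Step 23. The two carbonyls are flanked by fully substituted carbons, so they may react sluggishly. The ring conformation may also override the catalyst, which would erode facial selectivity at C2 or C7.

The fallback changes from reagent control to chelation control and sets out from 32. Buffered HF·pyridine first frees O8 and O19 to give the 8,19-dihydroxy dienedione F4. Zn(BH4)2 in Et2O then ties the C7 carbonyl to the free 8-OH, so the carbonyl points to the α face and hydride arrives from outside the ring, on the C17 side. C2 is reduced from the periphery. This gives the tetraol directly and rejoins the route at 34.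

Step 4. Hydroperoxide may add to the unhindered C20 terminus, or from the α face, which would spoil the regio- or facial selectivity on which C9 and C10 depend.

The fallback replaces nucleophilic epoxidation by hydroxyl-directed epoxidation and sets out from 5. Luche reduction (NaBH4, CeCl3·7H2O, MeOH) gives the 8β,14β-diol F5. VO(acac)2 and t-BuOOH deliver oxygen to C9=C10 syn to the allylic 8β-OH and give the epoxy diol F6. Dess–Martin periodinane oxidises both carbinols and returns to the route at 6.

Further compounds
F1 | step 22 | 2-vinyl-7-[(Z)-3-(tert-butyldiphenylsilyloxy)prop-1-enyl] trans-decalin-2α,7β-diol | C=C1CC[C@H](O[Si](C)(C)C(C)(C)C)[C@]2(C)[C@@](O)(C=C)[C@](O)(/C=C\CO[Si](c3ccccc3)(c3ccccc3)C(C)(C)C)[C@@](O[Si](CC)(CC)CC)([C@@H](C)CO[Si](C)(C)C(C)(C)C)[C@@H](O[Si](C)(C)C(C)(C)C)[C@@H]12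
F2 | step 22 | ten-membered dipotassium 2,6-bis-enolate (C5 and enolate geometry transient, not defined) | C=C1CC[C@H](O[Si](C)(C)C(C)(C)C)[C@]2(C)C([O-])=CCC(CO[Si](c3ccccc3)(c3ccccc3)C(C)(C)C)C=C([O-])[C@@](O[Si](CC)(CC)CC)([C@@H](C)CO[Si](C)(C)C(C)(C)C)[C@@H](O[Si](C)(C)C(C)(C)C)[C@@H]12.[K+].[K+]
F3 | step 22 | ten-membered bis(trimethylsilyl enol ether) (C5 and enol ether geometry transient, not defined) | C=C1CC[C@H](O[Si](C)(C)C(C)(C)C)[C@]2(C)C(O[Si](C)(C)C)=CCC(CO[Si](c3ccccc3)(c3ccccc3)C(C)(C)C)C=C(O[Si](C)(C)C)[C@@](O[Si](CC)(CC)CC)([C@@H](C)CO[Si](C)(C)C(C)(C)C)[C@@H](O[Si](C)(C)C(C)(C)C)[C@@H]12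
F4 | step 23 | 8,19-dihydroxy (3Z,5E)-3,5-diene-2,7-dione | C=C1CC[C@H](O[Si](C)(C)C(C)(C)C)[C@]2(C)C(=O)/C=C\C(CO[Si](c3ccccc3)(c3ccccc3)C(C)(C)C)=C/C(=O)[C@@](O)([C@@H](C)CO)[C@@H](O[Si](C)(C)C(C)(C)C)[C@@H]12
F5 | step 4 | 8β,14β-diol of the 11-methylene diene | C=C1CC[C@@H](O)[C@]2(C)CC[C@@H](O)C=C12
F6 | step 4 | 9β,10β-epoxy 8β,14β-diol | C=C1CC[C@@H](O)[C@]2(C)CC[C@@H](O)[C@H]3O[C@@]123
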